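The runs stem from a simulated flask for substances that don't exist, and the scatter is random.

Blue leaves 11.2% of its starting material at 3.00 d beside 53.4% of target, and 35.4% stands in neither column.

| flask | starting material | partner | remark | time |
|---|---|---|---|---|
| blue | 20 mM | 20 mM | run made earlier |  |
| violet | 20 mM | 28 mM | run made earlier |  |
| teal | 20 mM | 44 mM | run made earlier |  |
| green | 40 mM | 20 mM | run made earlier |  |
| Sunday's | 20 mM | 20.0 mM | everything together at the start | 3.0 d |
| Tuesday's | 20 mM (fed, over 40 h) | 20.0 mM | all else is in the flask from the start; the feed brings no volume worth counting | 3.0 d |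
| Friday's | 20 mM | 20.0 mM (fed, over 40 h) | all else is in the flask from the start; the feed brings no volume worth counting | 3.0 d |

- blue (time / d: target / %, starting material / %): 0.833: 27.3, 31.1; 1.67: 40.0, 19.2; 2.50: 49.3, 13.8; 3.00: 53.4, 11.2
- violet (time / d: target / %, starting material / %): 0.833: 26.8, 30.5; 1.67: 41.7, 18.7; 2.50: 48.1, 13.5; 4.00: 61.7, 6.3
- teal (time / d: target / %, starting material / %): 0.417: 20.5, 47.5; 1.25: 36.5, 22.8; 2.50: 50.9, 16.0; 4.00: 62.6, 9.3
- green (time / d: target / %, starting material / %): 0.250: 11.1, 53.7; 0.625: 22.4, 30.9; 1.67: 34.0, 15.5; 4.00: 43.4, 10.0

(each reading ± 1 percentage point)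

- the analysis behind the earlier runs scatters by 1 percentage point, standard deviation
- a reading or a percentage of target counts all its forms, free or not

* the flask with the highest amount of target, in percent of the starting material charged ("all alike" if they lie within 1.5 percentage points) (Sunday's / Tuesday's / Friday's / all alike)
* final target, as a percentage of the starting material charged, in Sunday's
* final target, as a percentage of the starting material charged, in Tuesday's
* final target, as a percentage of the starting material charged, in Friday's

The first setting is the amount of partner. By hand, more partner should give more target, but at 2.50 d violet and teal differ by 2.8 percentage points, with blue between them, against a scatter of 1 point. Sunday's repeats blue, so about 53.4% is expected.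

The second setting is the feed of starting material. Green, with twice the starting material, gives less target per charge than blue at 1.67 d, so a thin feed should help. However, fed material arrives on average 0.833 d late. Tuesday's can therefore be reckoned on a clock of 2.17 d, where blue's readings lie between 40.0% and 49.3%, which is lower than the 53.4% expected for Sunday's.

The third setting is the feed of partner. The reckoning joins the early demand to the supply. The feed ratio φ, early target demand divided by partner feed rate, uses teal's first reading, from a flask whose partner starts at 44 mM:

demand = 9.83 mM d⁻¹

feed = 12.0 mM d⁻¹

φ = 0.819

Friday's feed thus exceeds the reckoned demand, but only by 2.17 mM d⁻¹, so by this reckoning its free partner builds up slowly at first. This reckoning puts Tuesday's below Sunday's and, with Friday's partner arriving late, expects Friday's below Sunday's as well, without a number for Friday's.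

The forecast names Sunday's as the highest, with 53.5% (52% to 55%) for Sunday's, 51% (47% to 56%) for Tuesday's and 48% (41% to 53%) for Friday's. Of Friday's feed it says that it “roughly matches initial demand”.

The flasks give 52.6% for Sunday's, 47.9% for Tuesday's and 42.0% for Friday's, which stands 6 points below the forecast's value for Friday's.

    2 starting material → homo dimer (k = 0.540 L mol⁻¹ h⁻¹)
    crystals ⇌ target, rate k2*(cs2 - [target]) while solid is left; crystals form when [target] > cs2 (solubility = 5.30 mM, k = 0.220 h⁻¹)
    tight pair ⇌ loose pair (K = 2.10, k = 1.70 h⁻¹)
    partner + loose pair → isomer of the product (k = 3000 L mol⁻¹ h⁻¹)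
    starting material ⇌ dormant form (K = 0.900, k = 0.0490 h⁻¹)
    starting material ⇌ tight pair (K = 0.0310, k = 0.0290 h⁻¹)
    partner + tight pair → target (k = 1900 L mol⁻¹ h⁻¹)

With φ at 0.819, Friday's still holds 61.2% of its partner at 1.67 d, and its isomer of the product reaches 11.1% at 3.00 d, more than Sunday's 3.37%. The neighbouring flask feeds 8.0 mM of partner over the same 40 h, so its feed is 4.80 mM d⁻¹ and φ becomes 2.05, demand twice the feed. There partner is the limiting reagent, standing at 0% of its own charge at 3.00 d, with target at 19.0% and isomer of the product at 21.0% of the starting material charged.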